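Retrosynthesis: the C8 benzyl ether is removed last, and the C2–C3 bond of ring C is cut next. This returns an isomeric racemic acetal, a 4-methylene-1,3-benzodioxine in which C2 is held by O1 and by the enol ether oxygen of the future C4 carbonyl. The two C2–O bonds are then cut to a salicylic acid and veratraldehyde, and the methylene carbon (future C3) to a carbonyl methylenation.
Forward: ring A is fully substituted first, by two Dakin oxidation/ortho-formylation cycles on 2,3,4-trimethoxybenzaldehyde with a benzylation between them, then oxidation to the acid. Ring B arrives intact with veratraldehyde when the dioxinone ring closes; the lactone carbonyl is methylenated, and an acid-catalysed 1,3 oxygen-to-carbon shift turns the dioxine into ring C.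
Enabling feature: C2 carries O1 and the 3,4-dimethoxyphenyl ring and so ionises to a stabilised oxocarbenium ion, while C3–C4(=O), attached to the ring A carbon C4a next to O1, is released as an enol by that same ionisation.
Stereochemistry: the only stereocentre, C2 (S), is set in the rearrangement by the chiral counteranion of a confined Brønsted acid acting on the planar cation, so the racemic acetal converges; no later step touches C2.

Key step: step 9

Assumption: the sense of induction of the confined acid cannot be predicted with certainty; the route is written for the catalyst enantiomer that favours the (S) product.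

Step 1
Reactants: 1 2,3,4-trimethoxybenzaldehyde
Product: 3 2,3,4-trimethoxyphenol, via 2,3,4-trimethoxyphenyl formate 2 (not isolated)
Conditions: mCPBA, CH2Cl2, 0 °C to rt; aq. NaHCO3 wash; crude 2 then K2CO3 (cat.), MeOH, rt
Reagents that add atoms: mCPBA (3-chloroperoxybenzoic acid), O=C(OO)c1cccc(Cl)c1
Why: Baeyer–Villiger (Dakin-type) oxidation, in which the electron-rich aryl group migrates in the Criegee intermediate to give the formate, which is then methanolysed to the phenol.

Step 2
Reactants: 3 2,3,4-trimethoxyphenol
Product: 4 2-hydroxy-3,4,5-trimethoxybenzaldehyde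
Conditions: MgCl2, Et3N, (CH2O)n, MeCN, reflux; aq. HCl work-up
Reagents that add atoms: paraformaldehyde (formaldehyde), C=O
Why: Casnati–Skattebøl ortho-formylation, in which the magnesium phenoxide delivers formaldehyde to the only free ortho carbon and a second formaldehyde oxidises the resulting benzylic alkoxide to the aldehyde.

Step 3
Reactants: 4 2-hydroxy-3,4,5-trimethoxybenzaldehyde; 5 benzyl bromide
Product: 6 2-(benzyloxy)-3,4,5-trimethoxybenzaldehyde
Conditions: K2CO3, DMF, 50 °C
Reagents that add atoms: none
Why: Williamson etherification of the phenoxide masks the oxygen that becomes the C8 hydroxyl with a group that should survive peracid, base, Lewis acid and the titanium reagent and is removable at the end under neutral conditions.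

Step 4
Reactants: 6 2-(benzyloxy)-3,4,5-trimethoxybenzaldehyde
Product: 8 2-(benzyloxy)-3,4,5-trimethoxyphenol, via 2-(benzyloxy)-3,4,5-trimethoxyphenyl formate 7 (not isolated)
Conditions: mCPBA, CH2Cl2, 0 °C to rt; aq. NaHCO3 wash; crude 7 then K2CO3 (cat.), MeOH, rt
Reagents that add atoms: mCPBA (3-chloroperoxybenzoic acid), O=C(OO)c1cccc(Cl)c1
Why: a second Baeyer–Villiger (Dakin-type) oxidation, with aryl migration assured by the oxygenated ring and the benzyl ether inert to the peracid, installs the oxygen that becomes O1.

Step 5
Reactants: 8 2-(benzyloxy)-3,4,5-trimethoxyphenol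
Product: 9 3-(benzyloxy)-2-hydroxy-4,5,6-trimethoxybenzaldehyde
Conditions: MgCl2, Et3N, (CH2O)n, MeCN, reflux; aq. HCl work-up
Reagents that add atoms: paraformaldehyde (formaldehyde), C=O
Why: Casnati–Skattebøl ortho-formylation at the single remaining ring position, which lies ortho to the free phenol, brings in the carbon that becomes C4.

Step 6
Reactants: 9 3-(benzyloxy)-2-hydroxy-4,5,6-trimethoxybenzaldehyde
Product: 10 3-(benzyloxy)-2-hydroxy-4,5,6-trimethoxybenzoic acid
Conditions: NaClO2, NaH2PO4, 2-methyl-2-butene, t-BuOH/H2O, 0 °C to rt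
Reagents that add atoms: sodium chlorite, [Na+].[O-]Cl=O
Why: Pinnick oxidation takes the aldehyde to the acid under buffered conditions, the ring having no free position for chlorination and the alkene scavenging the hypochlorous acid.

Step 7
Reactants: 10 3-(benzyloxy)-2-hydroxy-4,5,6-trimethoxybenzoic acid; 11 3,4-dimethoxybenzaldehyde (veratraldehyde)
Product: 13 rac-8-(benzyloxy)-2-(3,4-dimethoxyphenyl)-5,6,7-trimethoxy-4H-1,3-benzodioxin-4-one, via bis(trimethylsilyl) salicylate 12 (not isolated)
Conditions: HMDS, THF, 60 °C, concentrate; then 11, TMSOTf (10 mol%), CH2Cl2, −78 to −30 °C; pyridine quench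
Reagents that add atoms: none
Why: Noyori-type silyl-mediated acetalisation, in which the silyl ester and silyl aryl ether condense with the TMSOTf-activated aldehyde and lose hexamethyldisiloxane to close the six-membered acylal at low temperature; the acetal centre forms racemic, which does not matter because it is erased in step 9.

Step 8
Reactants: 13 rac-8-(benzyloxy)-2-(3,4-dimethoxyphenyl)-5,6,7-trimethoxy-4H-1,3-benzodioxin-4-one
Product: 14 rac-8-(benzyloxy)-2-(3,4-dimethoxyphenyl)-5,6,7-trimethoxy-4-methylidene-4H-1,3-benzodioxine
Conditions: Cp2TiMe2, toluene/THF, 65 °C, dark; Et3N-deactivated silica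
Reagents that add atoms: dimethyltitanocene Cp2TiMe2, [CH3-].[CH3-].[Ti+4].[cH-]1cccc1.[cH-]1cccc1
Why: Petasis methylenation, in which thermally generated Cp2Ti=CH2 undergoes cycloaddition and cycloreversion with the lactone carbonyl under neutral, non-basic conditions that should leave the acylal carbon and the benzyl ether untouched.

Step 9
Reactants: 14 rac-8-(benzyloxy)-2-(3,4-dimethoxyphenyl)-5,6,7-trimethoxy-4-methylidene-4H-1,3-benzodioxine
Product: 16 (2S)-8-(benzyloxy)-2-(3,4-dimethoxyphenyl)-5,6,7-trimethoxychroman-4-one, via oxocarbenium enol ion pair 15 (not isolated)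
Conditions: chiral IDPi acid [N-triflyl imidodiphosphorimidate built from two homochiral 3,3'-bis(3,5-bis(trifluoromethyl)phenyl)-BINOL units] (5 mol%, the enantiomer that gives the (2S)-chromanone), 5 Å MS, toluene, −60 °C; Et3N quench
Reagents that add atoms: none
Why: Proposed new method: the confined acid activates the enol ether oxygen O3 of 14, the C2–O3 bond ionises because the cation at C2 is stabilised by O1 and by the 3,4-dimethoxyphenyl ring, and the enol released at C4 stays hydrogen-bonded to the chiral anion in ion pair 15. The enol carbon C3 then adds to C2 while the anion takes the enol proton, so the C4 ketone forms irreversibly and ring C closes in a 6-(enolendo)-endo-trig mode. The closest known reaction types are the Me2AlCl-promoted Petasis–Ferrier rearrangement of 4-methylene-1,3-dioxanes to tetrahydropyran-4-ones and the chiral phosphoric acid catalysed aza-Petasis–Ferrier rearrangement of racemic hemiaminal vinyl ethers, neither of which covers an enantioselective all-oxygen case on a benzo-fused acetal. The C2 stereocentre is controlled by the catalyst alone, since both enantiomers of 14 collapse to the same planar oxocarbenium ion and the anion pocket exposes one face of C2 to the tethered enol. The step needs productive cleavage of C2–O3 and not of C2–O1, which the substrate secures because O1 cleavage gives a phenol and a vinyl oxocarbenium ion that can only reclose, and it needs freedom from arene alkylation, which the fully substituted ring A guarantees. Water is excluded because it would divert 15 to veratraldehyde and the methyl ketone, and the low temperature keeps the product from re-ionising at C2.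

Step 10
Reactants: 16 (2S)-8-(benzyloxy)-2-(3,4-dimethoxyphenyl)-5,6,7-trimethoxychroman-4-one
Product: 17 (2S)-2-(3,4-dimethoxyphenyl)-8-hydroxy-5,6,7-trimethoxychroman-4-one
Conditions: H2 (1 atm), 10% Pd/C, EtOAc, rt
Reagents that add atoms: none
Why: heterogeneous hydrogenolysis of the benzyl aryl ether, which at 1 atm in a neutral solvent should be much faster than reduction of the aryl ketone or cleavage of the cyclic C2–O1 bond, and which offers C2 no pathway to epimerise.

Compound list
1 | 2,3,4-trimethoxybenzaldehyde | COc1ccc(C=O)c(OC)c1OC | starting material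
2 | 2,3,4-trimethoxyphenyl formate | COc1ccc(OC=O)c(OC)c1OC | intermediate
3 | 2,3,4-trimethoxyphenol | COc1ccc(O)c(OC)c1OC | intermediate
4 | 2-hydroxy-3,4,5-trimethoxybenzaldehyde | COc1cc(C=O)c(O)c(OC)c1OC | intermediate
5 | benzyl bromide | BrCc1ccccc1 | starting material
6 | 2-(benzyloxy)-3,4,5-trimethoxybenzaldehyde | COc1cc(C=O)c(OCc2ccccc2)c(OC)c1OC | intermediate
7 | 2-(benzyloxy)-3,4,5-trimethoxyphenyl formate | COc1cc(OC=O)c(OCc2ccccc2)c(OC)c1OC | intermediate
8 | 2-(benzyloxy)-3,4,5-trimethoxyphenol | COc1cc(O)c(OCc2ccccc2)c(OC)c1OC | intermediate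
9 | 3-(benzyloxy)-2-hydroxy-4,5,6-trimethoxybenzaldehyde | COc1c(C=O)c(O)c(OCc2ccccc2)c(OC)c1OC | intermediate
10 | 3-(benzyloxy)-2-hydroxy-4,5,6-trimethoxybenzoic acid | COc1c(C(=O)O)c(O)c(OCc2ccccc2)c(OC)c1OC | intermediate
11 | 3,4-dimethoxybenzaldehyde (veratraldehyde) | COc1ccc(C=O)cc1OC | starting material
12 | trimethylsilyl 3-(benzyloxy)-4,5,6-trimethoxy-2-[(trimethylsilyl)oxy]benzoate (bis(trimethylsilyl) salicylate) | COc1c(C(=O)O[Si](C)(C)C)c(O[Si](C)(C)C)c(OCc2ccccc2)c(OC)c1OC | intermediate
13 | rac-8-(benzyloxy)-2-(3,4-dimethoxyphenyl)-5,6,7-trimethoxy-4H-1,3-benzodioxin-4-one | COc1ccc(C2OC(=O)c3c(OC)c(OC)c(OC)c(OCc4ccccc4)c3O2)cc1OC | intermediate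
14 | rac-8-(benzyloxy)-2-(3,4-dimethoxyphenyl)-5,6,7-trimethoxy-4-methylidene-4H-1,3-benzodioxine | COc1ccc(C2OC(=C)c3c(OC)c(OC)c(OC)c(OCc4ccccc4)c3O2)cc1OC | intermediate
15 | oxocarbenium enol ion pair: [3-(benzyloxy)-2-(1-hydroxyvinyl)-4,5,6-trimethoxyphenyl](3,4-dimethoxybenzylidene)oxonium, counterion the catalyst anion (cation shown) | C=C(O)c1c(OC)c(OC)c(OC)c(OCc2ccccc2)c1[O+]=Cc1ccc(OC)c(OC)c1 | intermediate
16 | (2S)-8-(benzyloxy)-2-(3,4-dimethoxyphenyl)-5,6,7-trimethoxychroman-4-one | COc1ccc([C@@H]2CC(=O)c3c(OC)c(OC)c(OC)c(OCc4ccccc4)c3O2)cc1OC | intermediate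
17 | (2S)-2-(3,4-dimethoxyphenyl)-8-hydroxy-5,6,7-trimethoxychroman-4-one (CNP0179923.1) | COc1ccc([C@@H]2CC(=O)c3c(c(O)c(OC)c(OC)c3OC)O2)cc1OC | target

Total step count: 10
Longest linear sequence: 10 steps (1 to 17); compounds 5 and 11 enter as reagents-in-hand.

Steps most likely to fail

Step 9. Possible failures: the chiral anion may discriminate poorly between the two faces of the C2 oxocarbenium ion, adventitious achiral acid may drive a racemic background rearrangement, or traces of water may fragment the ion pair. The fallback uses established chemistry, sets out from 10 and returns at 16. Excess MeLi in THF at 0 °C should convert the lithium carboxylate of 10 directly into the methyl ketone 1-[3-(benzyloxy)-2-hydroxy-4,5,6-trimethoxyphenyl]ethan-1-one F1. Heating with N,N-dimethylformamide dimethyl acetal should give the enaminone (E)-1-[3-(benzyloxy)-2-hydroxy-4,5,6-trimethoxyphenyl]-3-(dimethylamino)prop-2-en-1-one F2, which on treatment with HCl in CH2Cl2 should close to the chromone 8-(benzyloxy)-5,6,7-trimethoxy-4H-chromen-4-one F3. Enantioselective conjugate addition of 3,4-dimethoxyphenylboronic acid to F3 with a divalent palladium catalyst, Pd(OCOCF3)2 and the tert-butyl pyridine-oxazoline ligand antipode that delivers the (S) product, NH4PF6, H2O, 1,2-dichloroethane, 60 °C, is a known asymmetric entry to flavanones and should give 16.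

Step 7. Possible failures: the electron-rich acylal may re-ionise under the Lewis acid so that ring closure stalls short of completion, or the hindered, electron-rich acid may protodecarboxylate. The fallback closes the ring oxidatively instead of by condensation, sets out from 9 and returns at 13. Alkylation of 9 with 3,4-dimethoxybenzyl chloride (K2CO3, DMF) should give 3-(benzyloxy)-2-[(3,4-dimethoxybenzyl)oxy]-4,5,6-trimethoxybenzaldehyde F4. Pinnick oxidation should give 3-(benzyloxy)-2-[(3,4-dimethoxybenzyl)oxy]-4,5,6-trimethoxybenzoic acid F5. DDQ in dry CH2Cl2 over 4 Å MS should then abstract hydride from the dimethoxybenzyl ether, and the neighbouring carboxyl should trap the resulting oxocarbenium ion to form 13.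

Step 8. Possible failures: carbonyl methylenation of the hindered aryl lactone may be incomplete, or the enol acetal may hydrolyse or rearrange racemically through trace acid during isolation. The fallback builds the exocyclic alkene by elimination instead of carbonyl olefination, sets out from 9 and returns at 14. Bromomethyllithium generated in situ (CH2Br2, n-BuLi, THF, −78 °C, on the preformed lithium phenoxide of 9, cold acetic acid quench) should give rac-1-[3-(benzyloxy)-2-hydroxy-4,5,6-trimethoxyphenyl]-2-bromoethan-1-ol F6. Acetalisation of this phenol/benzylic alcohol pair with 11 (PPTS, MgSO4, CH2Cl2) should give 8-(benzyloxy)-4-(bromomethyl)-2-(3,4-dimethoxyphenyl)-5,6,7-trimethoxy-4H-1,3-benzodioxine F7 as a mixture of diastereomers. E2 dehydrobromination with t-BuOK in THF at 0 °C, the standard route to exocyclic enol ether acetals, should give 14.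

Further compounds
F1 | step 9 | 1-[3-(benzyloxy)-2-hydroxy-4,5,6-trimethoxyphenyl]ethan-1-one | COc1c(C(C)=O)c(O)c(OCc2ccccc2)c(OC)c1OC
F2 | step 9 | (E)-1-[3-(benzyloxy)-2-hydroxy-4,5,6-trimethoxyphenyl]-3-(dimethylamino)prop-2-en-1-one | COc1c(C(=O)/C=C/N(C)C)c(O)c(OCc2ccccc2)c(OC)c1OC
F3 | step 9 | 8-(benzyloxy)-5,6,7-trimethoxy-4H-chromen-4-one | O=c1ccoc2c(OCc3ccccc3)c(OC)c(OC)c(OC)c12
F4 | step 7 | 3-(benzyloxy)-2-[(3,4-dimethoxybenzyl)oxy]-4,5,6-trimethoxybenzaldehyde | COc1ccc(COc2c(C=O)c(OC)c(OC)c(OC)c2OCc2ccccc2)cc1OC
F5 | step 7 | 3-(benzyloxy)-2-[(3,4-dimethoxybenzyl)oxy]-4,5,6-trimethoxybenzoic acid | COc1ccc(COc2c(C(=O)O)c(OC)c(OC)c(OC)c2OCc2ccccc2)cc1OC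
F6 | step 8 | rac-1-[3-(benzyloxy)-2-hydroxy-4,5,6-trimethoxyphenyl]-2-bromoethan-1-ol | COc1c(C(O)CBr)c(O)c(OCc2ccccc2)c(OC)c1OC
F7 | step 8 | 8-(benzyloxy)-4-(bromomethyl)-2-(3,4-dimethoxyphenyl)-5,6,7-trimethoxy-4H-1,3-benzodioxine (diastereomer mixture) | COc1ccc(C2OC(CBr)c3c(OC)c(OC)c(OC)c(OCc4ccccc4)c3O2)cc1OC
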